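**Strategy.** The 1,2-dioxane (ring numbered O1–O2–C3–C4–C5–C6; C3 bears methyl and 8-phenyloctyl, C6 methyl and the propanoic acid arm) is disconnected at C4–C5. This is the only ring bond joining two plain methylenes; every other ring bond ends at a peroxy oxygen or at a quaternary stereocentre. Both hindered C–O bonds and the O1–O2 link are therefore made on open-chain material by invertive epoxide openings. Ring-closing metathesis of the resulting ditertiary bis-allylic peroxide then closes the six-membered ring as C4=C5 in one operation. The metathesis substrate carries two differently protected hydroxymethyl arms (TBDPS, PMB), so the two side chains can be grown one at a time without a statistical step.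

Key step: step 7

Remark (assumption): acid-catalysed opening of the two 2,2-disubstituted glycidyl ethers by peroxide nucleophiles is taken to occur at the tertiary carbon with inversion, as is usual for this class.
Remark: in the twofold steps 5, 6 and 16 both sites react in the same operation; partly converted species are not numbered.
Remark: compound names use IUPAC locants, which differ from the ring numbering of the overview; ethereal H2O2 and all peroxidic intermediates are handled in solution behind a shield.

Step 1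
Reactants: 1 (R)-2-methylglycidol
Product: 2 tert-butyl{[(2S)-2-methyloxiran-2-yl]methoxy}diphenylsilane
Conditions: TBDPSCl, imidazole, CH2Cl2, 0 °C to rt
Reagents that add atoms: tert-butyl(chloro)diphenylsilane, CC(C)(C)[Si](Cl)(c1ccccc1)c1ccccc1
Why: Imidazole-promoted silylation of the primary alcohol (silyl ether formation) leaves the epoxide and its quaternary stereocentre untouched; the descriptor becomes S only because CH2OSi now outranks the ring CH2.

Step 2
Reactants: 1 (R)-2-methylglycidol
Product: 3 (2S)-2-{[(4-methoxybenzyl)oxy]methyl}-2-methyloxirane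
Conditions: NaH, PMBCl, Bu4NI (cat.), THF, 0 °C to rt
Reagents that add atoms: 4-methoxybenzyl chloride, COc1ccc(CCl)cc1
Why: Williamson ether synthesis on the sodium alkoxide; the only base-induced side path, Payne rearrangement, is degenerate for 2-methylglycidol and returns the same enantiomer, so the stereocentre is kept (descriptor S by priority change only).

Step 3
Reactants: 2 tert-butyl{[(2S)-2-methyloxiran-2-yl]methoxy}diphenylsilane; 4 hydrogen peroxide
Product: 5 (2R)-3-[(tert-butyldiphenylsilyl)oxy]-2-hydroperoxy-2-methylpropan-1-ol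
Conditions: H2O2 (extracted from 50% aq. into Et2O, dried over MgSO4, 8 equiv), H3PMo12O40 (3 mol%), Et2O, rt
Reagents that add atoms: none
Why: Acid-catalysed perhydrolysis of a 2,2-disubstituted epoxide (nucleophilic epoxide ring-opening): the activated epoxide is attacked at the tertiary carbon, which carries most of the positive charge, from the face opposite the departing oxygen, so the C–OOH stereocentre is set with inversion (S epoxide carbon to R hydroperoxide), the electron-withdrawing CH2OSi group disfavouring a free cation and hence racemisation, while excess H2O2 suppresses a second alkylation.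

Step 4
Reactants: 5 (2R)-3-[(tert-butyldiphenylsilyl)oxy]-2-hydroperoxy-2-methylpropan-1-ol; 3 (2S)-2-{[(4-methoxybenzyl)oxy]methyl}-2-methyloxirane
Product: 6 (2R)-2-({(2R)-1-[(tert-butyldiphenylsilyl)oxy]-3-hydroxy-2-methylpropan-2-yl}peroxy)-3-[(4-methoxybenzyl)oxy]-2-methylpropan-1-ol
Conditions: 5 (1.3 equiv), H3PMo12O40 (5 mol%), Et2O–CH2Cl2 (ca. 1 M), 0 °C to rt
Reagents that add atoms: none
Why: Acid-catalysed ring-opening of an epoxide by an alkyl hydroperoxide, the same event that gives bis(β-hydroxyalkyl) peroxides when epoxide perhydrolysis is run short of H2O2: the α-effect OOH group is a better nucleophile than the neopentyl OH, attack again takes place at the tertiary carbon with inversion and so sets the second quaternary peroxy stereocentre (R), and the small PMB-oxymethyl arm on the electrophile keeps the approach of the bulky nucleophile as open as possible.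

Step 5
Reactants: 6 (2R)-2-({(2R)-1-[(tert-butyldiphenylsilyl)oxy]-3-hydroxy-2-methylpropan-2-yl}peroxy)-3-[(4-methoxybenzyl)oxy]-2-methylpropan-1-ol
Product: 7 (2S)-2-({(2S)-1-[(tert-butyldiphenylsilyl)oxy]-2-methyl-3-oxopropan-2-yl}peroxy)-3-[(4-methoxybenzyl)oxy]-2-methylpropanal
Conditions: Dess–Martin periodinane (2.6 equiv), CH2Cl2, 0 °C to rt
Reagents that add atoms: none
Why: Dess–Martin oxidation converts both neopentyl carbinols to aldehydes under near-neutral conditions; the α-peroxy aldehydes have no α-hydrogen, so they cannot epimerise or undergo base-type peroxide fragmentation, and the descriptors change to S,S by priority only.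

Step 6
Reactants: 7 (2S)-2-({(2S)-1-[(tert-butyldiphenylsilyl)oxy]-2-methyl-3-oxopropan-2-yl}peroxy)-3-[(4-methoxybenzyl)oxy]-2-methylpropanal; 8 methyltriphenylphosphonium bromide
Product: 10 (2R)-1-(tert-butyldiphenylsilyloxy)-2-methylbut-3-en-2-yl (2R)-1-(4-methoxybenzyloxy)-2-methylbut-3-en-2-yl peroxide, via methylidenetriphenylphosphorane 9 (not isolated)
Conditions: 8 (3 equiv), NaHMDS (2.8 equiv), THF, 0 °C; then 7, −78 °C to 0 °C
Reagents that add atoms: none
Why: Twofold Wittig methylenation of non-enolisable aldehydes; at low temperature the ylide adds to C=O far faster than it can attack a ditertiary O–O bond, and the peroxy carbons, having no hydrogen, are not at risk (descriptors return to R,R by priority only).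

Step 7
Reactants: 10 (2R)-1-(tert-butyldiphenylsilyloxy)-2-methylbut-3-en-2-yl (2R)-1-(4-methoxybenzyloxy)-2-methylbut-3-en-2-yl peroxide
Product: 11 (3R,6R)-3-[(tert-butyldiphenylsilyloxy)methyl]-6-[(4-methoxybenzyloxy)methyl]-3,6-dimethyl-3,6-dihydro-1,2-dioxine
Conditions: Grubbs second-generation Ru carbene (5–10 mol%), CH2Cl2 (0.005 M), 40 °C, Ar sparge
Reagents that add atoms: none
Why: The ruthenium methylidene engages one vinyl group by [2+2] cycloaddition and cycloreversion (loss of ethene) to give a substrate-bound alkylidene, which forms a ruthenacyclobutane with the second vinyl group and collapses to the ring alkene C4=C5 while regenerating the methylidene (Chauvin mechanism, ring-closing olefin metathesis). The closest known reaction type is the ring-closing metathesis of unsaturated dialkyl peroxides to 3,6-dihydro-1,2-dioxines. The single ring, the six-membered O1–O2–C3–C4=C5–C6 dihydrodioxine, is closed by C=C bond formation between the two vinyl CH carbons on a chain that already contains the O–O bond, and the endocyclic alkene is necessarily cis. No stereocentre is created; C3 and C6 are quaternary, do not take part in the bond reorganisation and cannot epimerise, so the R,R configuration set in steps 3 and 4 is carried through unchanged. The step needs cyclisation to win over intermolecular metathesis and the O–O bond to survive the carbene: the two fully substituted allylic carbons disfavour homodimerisation of either vinyl group and bias the chain towards the folded conformer (gem-disubstituent effect), high dilution and removal of ethene help further, and a ditertiary peroxide has no α-hydrogen through which ruthenium could trigger fragmentation.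

Step 8
Reactants: 11 (3R,6R)-3-[(tert-butyldiphenylsilyloxy)methyl]-6-[(4-methoxybenzyloxy)methyl]-3,6-dimethyl-3,6-dihydro-1,2-dioxine
Product: 12 (3R,6R)-3-[(tert-butyldiphenylsilyloxy)methyl]-6-[(4-methoxybenzyloxy)methyl]-3,6-dimethyl-1,2-dioxane
Conditions: KO2CN=NCO2K (excess, portionwise), AcOH, MeOH–CH2Cl2, 0 °C to rt
Reagents that add atoms: none
Why: Diimide reduction (concerted syn transfer of two hydrogens from HN=NH) saturates the cis C4=C5 bond and leaves the O–O bond, which catalytic hydrogenation would cleave, intact; it is placed directly after ring closure so that all later chemistry runs on a saturated ditertiary 1,2-dioxane that is as inert as a di-tert-alkyl peroxide.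

Step 9
Reactants: 12 (3R,6R)-3-[(tert-butyldiphenylsilyloxy)methyl]-6-[(4-methoxybenzyloxy)methyl]-3,6-dimethyl-1,2-dioxane
Product: 13 {(3R,6R)-6-[(tert-butyldiphenylsilyloxy)methyl]-3,6-dimethyl-1,2-dioxan-3-yl}methanol
Conditions: DDQ, CH2Cl2–pH 7 buffer (10:1), 0 °C to rt
Reagents that add atoms: none
Why: Oxidative cleavage of the p-methoxybenzyl ether by DDQ (hydride abstraction, hydrolysis of the oxocarbenium ion) frees one arm selectively because the silyl ether, the dialkyl peroxide and the saturated ring offer DDQ nothing to oxidise.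

Step 10
Reactants: 13 {(3R,6R)-6-[(tert-butyldiphenylsilyloxy)methyl]-3,6-dimethyl-1,2-dioxan-3-yl}methanol
Product: 14 (3R,6R)-6-[(tert-butyldiphenylsilyloxy)methyl]-3,6-dimethyl-1,2-dioxane-3-carbaldehyde
Conditions: Dess–Martin periodinane, CH2Cl2, 0 °C to rt
Reagents that add atoms: none
Why: Dess–Martin oxidation of the neopentyl primary alcohol gives an α-peroxy aldehyde that has no α-hydrogen and is used directly.

Step 11
Reactants: 15 7-phenylheptan-1-ol
Product: 16 (7-bromoheptyl)benzene
Conditions: CBr4, PPh3, CH2Cl2, 0 °C to rt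
Reagents that add atoms: carbon tetrabromide, BrC(Br)(Br)Br
Why: Appel reaction: SN2 displacement of the alkoxyphosphonium leaving group by bromide on an unhindered primary carbon.

Step 12
Reactants: 16 (7-bromoheptyl)benzene
Product: 17 (7-phenylheptyl)triphenylphosphonium bromide
Conditions: PPh3, MeCN, reflux
Reagents that add atoms: triphenylphosphine, c1ccc(cc1)P(c1ccccc1)c1ccccc1
Why: SN2 quaternisation of triphenylphosphine by the primary bromide (phosphonium salt formation), the salt being expected to crystallise.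

Step 13
Reactants: 14 (3R,6R)-6-[(tert-butyldiphenylsilyloxy)methyl]-3,6-dimethyl-1,2-dioxane-3-carbaldehyde; 17 (7-phenylheptyl)triphenylphosphonium bromide
Product: 19 tert-butyl({(3R,6R)-3,6-dimethyl-6-[(1Z)-8-phenyloct-1-en-1-yl]-1,2-dioxan-3-yl}methoxy)diphenylsilane, via (7-phenylheptylidene)triphenylphosphorane 18 (not isolated)
Conditions: 17, NaHMDS, THF, 0 °C; then 14, −78 °C to rt
Reagents that add atoms: none
Why: Wittig olefination with a non-stabilised ylide joins the seven-carbon arm to the non-enolisable aldehyde, the predominantly Z geometry being of no consequence because the alkene is saturated in step 16.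

Step 14
Reactants: 19 tert-butyl({(3R,6R)-3,6-dimethyl-6-[(1Z)-8-phenyloct-1-en-1-yl]-1,2-dioxan-3-yl}methoxy)diphenylsilane
Product: 20 {(3R,6R)-3,6-dimethyl-6-[(1Z)-8-phenyloct-1-en-1-yl]-1,2-dioxan-3-yl}methanol
Conditions: Bu4NF, AcOH, THF, 0 °C to rt
Reagents that add atoms: none
Why: Fluoride-induced desilylation driven by Si–F bond formation, buffered with acetic acid; the peroxide (no α-hydrogen) and the isolated alkene are inert.

Step 15
Reactants: 20 {(3R,6R)-3,6-dimethyl-6-[(1Z)-8-phenyloct-1-en-1-yl]-1,2-dioxan-3-yl}methanol; 21 methyl (triphenylphosphoranylidene)acetate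
Product: 23 methyl (2E)-3-{(3R,6R)-3,6-dimethyl-6-[(1Z)-8-phenyloct-1-en-1-yl]-1,2-dioxan-3-yl}prop-2-enoate, via dioxane carbaldehyde 22 (not isolated)
Conditions: Dess–Martin periodinane, CH2Cl2, rt; then 21 (3 equiv), same flask, rt
Reagents that add atoms: none
Why: One-pot Dess–Martin oxidation and Wittig olefination with a stabilised ylide, so that the α-peroxy aldehyde is trapped as formed; the expected E geometry is irrelevant because the alkene is reduced next.

Step 16
Reactants: 23 methyl (2E)-3-{(3R,6R)-3,6-dimethyl-6-[(1Z)-8-phenyloct-1-en-1-yl]-1,2-dioxan-3-yl}prop-2-enoate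
Product: 24 methyl 3-[(3R,6S)-3,6-dimethyl-6-(8-phenyloctyl)-1,2-dioxan-3-yl]propanoate
Conditions: KO2CN=NCO2K (large excess, portionwise), AcOH, MeOH–CH2Cl2, 0 °C to rt
Reagents that add atoms: none
Why: Diimide reduction saturates the isolated Z alkene and the enoate C=C in one operation without touching the O–O bond, the ester or the arene; the descriptor of the phenyloctyl-bearing carbon changes from R to S by priority only.

Step 17
Reactants: 24 methyl 3-[(3R,6S)-3,6-dimethyl-6-(8-phenyloctyl)-1,2-dioxan-3-yl]propanoate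
Product: 25 3-[(3R,6S)-3,6-dimethyl-6-(8-phenyloctyl)-1,2-dioxan-3-yl]propanoic acid
Conditions: LiOH·H2O, THF–MeOH–H2O, 0 °C to rt; then 1 M HCl to pH 3
Reagents that add atoms: lithium hydroxide, [Li+].[OH-]
Why: Saponification (acyl substitution by hydroxide) of the methyl ester followed by acidification; a ditertiary peroxide without α-hydrogen cannot undergo Kornblum–DeLaMare cleavage under base, so the ring survives.

**Compound list**

1 | (R)-2-methylglycidol, [(2R)-2-methyloxiran-2-yl]methanol | C[C@]1(CO1)CO | starting material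
2 | tert-butyl{[(2S)-2-methyloxiran-2-yl]methoxy}diphenylsilane | C[C@]1(CO1)CO[Si](c2ccccc2)(c2ccccc2)C(C)(C)C | intermediate
3 | (2S)-2-{[(4-methoxybenzyl)oxy]methyl}-2-methyloxirane | C[C@]1(CO1)COCc2ccc(OC)cc2 | intermediate
4 | hydrogen peroxide | OO | starting material
5 | (2R)-3-[(tert-butyldiphenylsilyl)oxy]-2-hydroperoxy-2-methylpropan-1-ol | C[C@](OO)(CO[Si](c1ccccc1)(c1ccccc1)C(C)(C)C)CO | intermediate
6 | (2R)-2-({(2R)-1-[(tert-butyldiphenylsilyl)oxy]-3-hydroxy-2-methylpropan-2-yl}peroxy)-3-[(4-methoxybenzyl)oxy]-2-methylpropan-1-ol | C[C@](OO[C@@](C)(COCc1ccc(OC)cc1)CO)(CO[Si](c1ccccc1)(c1ccccc1)C(C)(C)C)CO | intermediate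
7 | (2S)-2-({(2S)-1-[(tert-butyldiphenylsilyl)oxy]-2-methyl-3-oxopropan-2-yl}peroxy)-3-[(4-methoxybenzyl)oxy]-2-methylpropanal | C[C@](OO[C@@](C)(COCc1ccc(OC)cc1)C=O)(CO[Si](c1ccccc1)(c1ccccc1)C(C)(C)C)C=O | intermediate
8 | methyltriphenylphosphonium bromide | C[P+](c1ccccc1)(c1ccccc1)c1ccccc1.[Br-] | starting material
9 | methylidenetriphenylphosphorane | C=P(c1ccccc1)(c1ccccc1)c1ccccc1 | intermediate
10 | (2R)-1-(tert-butyldiphenylsilyloxy)-2-methylbut-3-en-2-yl (2R)-1-(4-methoxybenzyloxy)-2-methylbut-3-en-2-yl peroxide | C[C@](OO[C@@](C)(COCc1ccc(OC)cc1)C=C)(CO[Si](c1ccccc1)(c1ccccc1)C(C)(C)C)C=C | intermediate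
11 | (3R,6R)-3-[(tert-butyldiphenylsilyloxy)methyl]-6-[(4-methoxybenzyloxy)methyl]-3,6-dimethyl-3,6-dihydro-1,2-dioxine | C[C@]1(CO[Si](c2ccccc2)(c2ccccc2)C(C)(C)C)C=C[C@](C)(COCc2ccc(OC)cc2)OO1 | intermediate
12 | (3R,6R)-3-[(tert-butyldiphenylsilyloxy)methyl]-6-[(4-methoxybenzyloxy)methyl]-3,6-dimethyl-1,2-dioxane | C[C@]1(CO[Si](c2ccccc2)(c2ccccc2)C(C)(C)C)CC[C@](C)(COCc2ccc(OC)cc2)OO1 | intermediate
13 | {(3R,6R)-6-[(tert-butyldiphenylsilyloxy)methyl]-3,6-dimethyl-1,2-dioxan-3-yl}methanol | C[C@]1(CO[Si](c2ccccc2)(c2ccccc2)C(C)(C)C)CC[C@](C)(CO)OO1 | intermediate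
14 | (3R,6R)-6-[(tert-butyldiphenylsilyloxy)methyl]-3,6-dimethyl-1,2-dioxane-3-carbaldehyde | C[C@]1(CO[Si](c2ccccc2)(c2ccccc2)C(C)(C)C)CC[C@](C)(C=O)OO1 | intermediate
15 | 7-phenylheptan-1-ol | OCCCCCCCc1ccccc1 | starting material
16 | (7-bromoheptyl)benzene | BrCCCCCCCc1ccccc1 | intermediate
17 | (7-phenylheptyl)triphenylphosphonium bromide | [Br-].c1ccccc1CCCCCCC[P+](c1ccccc1)(c1ccccc1)c1ccccc1 | intermediate
18 | (7-phenylheptylidene)triphenylphosphorane | c1ccccc1CCCCCCC=P(c1ccccc1)(c1ccccc1)c1ccccc1 | intermediate
19 | tert-butyl({(3R,6R)-3,6-dimethyl-6-[(1Z)-8-phenyloct-1-en-1-yl]-1,2-dioxan-3-yl}methoxy)diphenylsilane | C[C@]1(CO[Si](c2ccccc2)(c2ccccc2)C(C)(C)C)CC[C@](C)(/C=C\CCCCCCc2ccccc2)OO1 | intermediate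
20 | {(3R,6R)-3,6-dimethyl-6-[(1Z)-8-phenyloct-1-en-1-yl]-1,2-dioxan-3-yl}methanol | C[C@]1(CO)CC[C@](C)(/C=C\CCCCCCc2ccccc2)OO1 | intermediate
21 | methyl (triphenylphosphoranylidene)acetate | COC(=O)C=P(c1ccccc1)(c1ccccc1)c1ccccc1 | starting material
22 | (3R,6R)-3,6-dimethyl-6-[(1Z)-8-phenyloct-1-en-1-yl]-1,2-dioxane-3-carbaldehyde | C[C@]1(C=O)CC[C@](C)(/C=C\CCCCCCc2ccccc2)OO1 | intermediate
23 | methyl (2E)-3-{(3R,6R)-3,6-dimethyl-6-[(1Z)-8-phenyloct-1-en-1-yl]-1,2-dioxan-3-yl}prop-2-enoate | C[C@]1(/C=C/C(=O)OC)CC[C@](C)(/C=C\CCCCCCc2ccccc2)OO1 | intermediate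
24 | methyl 3-[(3R,6S)-3,6-dimethyl-6-(8-phenyloctyl)-1,2-dioxan-3-yl]propanoate | C[C@]1(CCCCCCCCc2ccccc2)CC[C@](C)(CCC(=O)OC)OO1 | intermediate
25 | 3-[(3R,6S)-3,6-dimethyl-6-(8-phenyloctyl)-1,2-dioxan-3-yl]propanoic acid (CNP0390528.1) | C[C@]1(CCCCCCCCc2ccccc2)CC[C@](C)(CCC(=O)O)OO1 | target

**Step count.** Total: 17 steps. Longest linear sequence: 14 steps (1, 3–10, 13–17); step 2 and steps 11–12 are side branches.

**Steps most likely to fail**

Step 4. The bimolecular opening may be outrun by acid-induced fragmentation of the isolated β-hydroxy hydroperoxide, by rearrangement of the epoxide to a carbonyl compound, or by attack through the hydroxyl instead of the hydroperoxy group. The fallback sets out from 2 and 4 and returns at 13; it replaces the hetero-union by a C2-symmetric homo-union in which the hydroperoxide is never isolated or rationed. Epoxide 2 (2.2 equiv) is treated with H2O2 (1 equiv) and phosphomolybdic acid in one flask, so that 5 formed in situ is intercepted by a second molecule of the same epoxide to give (2R,2'R)-2,2'-peroxybis{3-[(tert-butyldiphenylsilyl)oxy]-2-methylpropan-1-ol} F1. Dess–Martin oxidation should give (2S,2'S)-2,2'-peroxybis{3-[(tert-butyldiphenylsilyl)oxy]-2-methylpropanal} F2, and twofold Wittig methylenation with 9 bis[(2R)-1-(tert-butyldiphenylsilyloxy)-2-methylbut-3-en-2-yl] peroxide F3. Ring-closing metathesis then gives (3R,6R)-3,6-bis[(tert-butyldiphenylsilyloxy)methyl]-3,6-dimethyl-3,6-dihydro-1,2-dioxine F4, and diimide (3R,6R)-3,6-bis[(tert-butyldiphenylsilyloxy)methyl]-3,6-dimethyl-1,2-dioxane F5. A deliberately incomplete monodesilylation (Bu4NF/AcOH, about 1 equiv, recovered F5 recycled) delivers 13, because the two silyl ethers of C2-symmetric F5 are homotopic and either cleavage gives the same alcohol. The price is one statistical step.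

Step 7. The catalyst may fail to load onto either vinyl group, each of which sits on a fully substituted carbon, and decompose before turnover; ruthenium-induced isomerisation of the allylic peroxide is a second possible drain. The fallback sets out from 7 and returns at 11; it is a relay ring-closing metathesis. Dialdehyde 7 is olefinated on both sides with hex-5-en-1-ylidenetriphenylphosphorane F6, made from commercial (hex-5-en-1-yl)triphenylphosphonium bromide with NaHMDS in THF at −78 °C. This gives (2R)-1-(tert-butyldiphenylsilyloxy)-2-methylnona-3(Z),8-dien-2-yl (2R)-1-(4-methoxybenzyloxy)-2-methylnona-3(Z),8-dien-2-yl peroxide F7. The ruthenium carbene then initiates at an unhindered terminal alkene, extrudes cyclopentene and so places the carbene directly on the hindered CH next to the quaternary carbon. Closure onto the other arm gives 11 with loss of two cyclopentene and one ethene.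

Step 6. The strongly basic ylide may fragment the α-peroxy aldehyde (retro-aldol-type cleavage of a β-peroxy alkoxide) or attack the O–O bond before both carbonyl groups are converted. The fallback sets out from 7 and returns at 10; it is a Peterson olefination. Addition of (trimethylsilyl)methylmagnesium chloride with CeCl3 (THF, −78 °C) to both aldehydes should give the bis(β-hydroxysilane), (2S)-1-(tert-butyldiphenylsilyloxy)-3-hydroxy-2-methyl-4-(trimethylsilyl)butan-2-yl (2S)-3-hydroxy-1-(4-methoxybenzyloxy)-2-methyl-4-(trimethylsilyl)butan-2-yl peroxide F8, as carbinol epimers of no consequence. Acid-promoted anti-elimination (BF3·OEt2, CH2Cl2, 0 °C) then releases both vinyl groups to give 10.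

**Further compounds**

F1 | step 4 | (2R,2'R)-2,2'-peroxybis{3-[(tert-butyldiphenylsilyl)oxy]-2-methylpropan-1-ol} | C[C@](OO[C@@](C)(CO[Si](c1ccccc1)(c1ccccc1)C(C)(C)C)CO)(CO[Si](c1ccccc1)(c1ccccc1)C(C)(C)C)CO
F2 | step 4 | (2S,2'S)-2,2'-peroxybis{3-[(tert-butyldiphenylsilyl)oxy]-2-methylpropanal} | C[C@](OO[C@@](C)(CO[Si](c1ccccc1)(c1ccccc1)C(C)(C)C)C=O)(CO[Si](c1ccccc1)(c1ccccc1)C(C)(C)C)C=O
F3 | step 4 | bis[(2R)-1-(tert-butyldiphenylsilyloxy)-2-methylbut-3-en-2-yl] peroxide | C[C@](OO[C@@](C)(CO[Si](c1ccccc1)(c1ccccc1)C(C)(C)C)C=C)(CO[Si](c1ccccc1)(c1ccccc1)C(C)(C)C)C=C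
F4 | step 4 | (3R,6R)-3,6-bis[(tert-butyldiphenylsilyloxy)methyl]-3,6-dimethyl-3,6-dihydro-1,2-dioxine | C[C@]1(CO[Si](c2ccccc2)(c2ccccc2)C(C)(C)C)C=C[C@](C)(CO[Si](c2ccccc2)(c2ccccc2)C(C)(C)C)OO1
F5 | step 4 | (3R,6R)-3,6-bis[(tert-butyldiphenylsilyloxy)methyl]-3,6-dimethyl-1,2-dioxane | C[C@]1(CO[Si](c2ccccc2)(c2ccccc2)C(C)(C)C)CC[C@](C)(CO[Si](c2ccccc2)(c2ccccc2)C(C)(C)C)OO1
F6 | step 7 | hex-5-en-1-ylidenetriphenylphosphorane | C=CCCCC=P(c1ccccc1)(c1ccccc1)c1ccccc1
F7 | step 7 | (2R)-1-(tert-butyldiphenylsilyloxy)-2-methylnona-3(Z),8-dien-2-yl (2R)-1-(4-methoxybenzyloxy)-2-methylnona-3(Z),8-dien-2-yl peroxide | C[C@](OO[C@@](C)(COCc1ccc(OC)cc1)/C=C\CCCC=C)(CO[Si](c1ccccc1)(c1ccccc1)C(C)(C)C)/C=C\CCCC=C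
F8 | step 6 | (2S)-1-(tert-butyldiphenylsilyloxy)-3-hydroxy-2-methyl-4-(trimethylsilyl)butan-2-yl (2S)-3-hydroxy-1-(4-methoxybenzyloxy)-2-methyl-4-(trimethylsilyl)butan-2-yl peroxide (carbinol centres unassigned, mixture) | C[C@](OO[C@@](C)(COCc1ccc(OC)cc1)C(O)C[Si](C)(C)C)(CO[Si](c1ccccc1)(c1ccccc1)C(C)(C)C)C(O)C[Si](C)(C)C
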